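The ten-membered carbocycle is cut at C1(sp2)–C2(sp3) (germacrane numbering), where the (E)-C1=C10 alkene meets the C2–C3 bridge. The C2–C3–C4=C5 segment is read as a latent 2-substituted 1,3-diene: chemoselective 9-BBN hydroboration of its terminal vinyl group gives a homoallylic borane, which an intramolecular B-alkyl Suzuki–Miyaura coupling joins to a C1 (E)-vinyl iodide, closing the ring and fixing the C1=C10 geometry in one operation. The acyclic precursor already holds the trans-fused α-methylene-γ-lactone and the C6/C7/C8 stereotriad, set by chromium-mediated allylation of a (Z)-dienal with a bromomethylbutenolide derived from (S)-epichlorohydrin; the C15 ester is attached before ring closure.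

Key step: step 16

Remark: germacrane numbering is used throughout (C1=C10 with C14 methyl on C10; C4=C5 with C15 oxymethylene on C4; C6 carbinol; C7 and C8 ring fusion; C11=C13 exocyclic methylene; C12 lactone carbonyl). Methyl 4-hydroxybut-2-ynoate is taken as purchasable.

Step 1
Reactants: 1 (S)-epichlorohydrin; 2 ethynyltrimethylsilane
Product: 3 (2S)-1-chloro-5-(trimethylsilyl)pent-4-yn-2-ol
Conditions: 2, n-BuLi, THF, −78 °C; BF3·OEt2; then 1, −78 °C
Reagents that add atoms: none
Why: BF3-promoted alkynylation of the epoxide (SN2 opening by the lithium acetylide at the unsubstituted oxirane carbon) leaves the stereocentre that becomes C8 untouched.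

Step 2
Reactants: 3
Product: 6 (3S)-hex-1-en-5-yn-3-ol, via silyl epoxide 4 (not isolated), via silyl enynol 5 (not isolated)
Conditions: Me3S+ I− (4 equiv), n-BuLi (5 equiv), THF, −20 °C to rt; then K2CO3, MeOH, rt
Reagents that add atoms: trimethylsulfonium iodide C[S+](C)C.[I-]
Why: Base closes the chlorohydrin to the epoxide, the Corey–Chaykovsky ylide opens it at CH2 and the sulfonium betaine eliminates dimethyl sulfide (one-carbon epoxide-to-allylic-alcohol homologation), after which methanolic carbonate removes the alkynyl silyl group; the carbinol centre is not involved.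

Step 3
Reactants: 6
Product: 8 (3S,5E)-6-iodo-5-methylhexa-1,5-dien-3-ol, via alkenylalane 7 (not isolated)
Conditions: AlMe3 (3 equiv), Cp2ZrCl2 (0.25 equiv), CH2Cl2, 0 °C to rt; then iodine, THF, −30 to 0 °C
Reagents that add atoms: trimethylaluminium C[Al](C)C; iodine [I][I]
Why: Negishi zirconium-catalysed carboalumination adds methyl and aluminium syn across the terminal alkyne (methyl to the internal carbon) and iodinolysis of the C–Al bond proceeds with retention, so the (E)-vinyl iodide (C1, with C14 on C10) should result.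

Step 4
Reactants: 8; 9 2-(bromomethyl)prop-2-enoic acid
Product: 10 (3S,5E)-6-iodo-5-methylhexa-1,5-dien-3-yl 2-(bromomethyl)prop-2-enoate
Conditions: DCC, DMAP (5 mol%), CH2Cl2, 0 °C
Reagents that add atoms: none
Why: Steglich esterification of the secondary allylic alcohol without touching the carbinol C–O bond; low temperature and catalytic DMAP limit substitution at the allylic bromide.

Step 5
Reactants: 10
Product: 11 (5S)-3-(bromomethyl)-5-[(2E)-3-iodo-2-methylprop-2-en-1-yl]furan-2(5H)-one
Conditions: second-generation Grubbs catalyst RuCl2(=CHPh)(H2IMes)(PCy3) (5 mol%), CH2Cl2, 40 °C, 5 mM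
Reagents that add atoms: none
Why: Ring-closing metathesis between the vinyl group and the acrylate methylene expels ethene and closes the butenolide (C7=C11); the hindered trisubstituted vinyl iodide should not engage the ruthenium carbene and C8 is untouched.

Step 6
Reactants: 12 methyl 4-hydroxybut-2-ynoate
Product: 13 methyl 4-[(triethylsilyl)oxy]but-2-ynoate
Conditions: Et3SiCl, imidazole, CH2Cl2, 0 °C
Reagents that add atoms: chlorotriethylsilane CC[Si](Cl)(CC)CC
Why: Standard silylation of a primary propargylic alcohol; the triethylsilyl ether is chosen so that it can later be removed beside a secondary tert-butyldimethylsilyl ether.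

Step 7
Reactants: 13; 14 vinylmagnesium bromide
Product: 15 methyl (2Z)-3-{[(triethylsilyl)oxy]methyl}penta-2,4-dienoate
Conditions: 14 (2.4 equiv), CuBr·SMe2 (1.2 equiv), THF, −78 °C; then 13; MeOH then aq. NH4Cl at −78 °C
Reagents that add atoms: none
Why: Conjugate addition of the divinylcuprate to the ynoate is a syn-carbocupration, and protonation of the alkenylcopper at −78 °C before it can equilibrate places the vinyl group cis to H, so the ester (C6) and the oxymethylene (C15) end up cis across C4=C5.

Step 8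
Reactants: 15
Product: 16 (2Z)-3-{[(triethylsilyl)oxy]methyl}penta-2,4-dien-1-ol
Conditions: i-Bu2AlH (2.2 equiv), CH2Cl2, −78 °C; aq. potassium sodium tartrate
Reagents that add atoms: none
Why: 1,2-Reduction of the conjugated ester by the aluminium hydride at low temperature, with the alkene geometry retained.

Step 9
Reactants: 16
Product: 17 (2Z)-3-{[(triethylsilyl)oxy]methyl}penta-2,4-dienal
Conditions: activated MnO2 (15 equiv), CH2Cl2, rt
Reagents that add atoms: none
Why: Neutral allylic oxidation with MnO2 should keep the Z geometry; the vinyl group is trans to the formyl group, so oxa-electrocyclisation of the dienal is not possible.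

Step 10
Reactants: 18 {[tert-butyl(dimethyl)silyl]oxy}acetaldehyde; 19 ethyl 2-(triphenyl-λ5-phosphanylidene)propanoate
Product: 20 ethyl (2E)-4-{[tert-butyl(dimethyl)silyl]oxy}-2-methylbut-2-enoate
Conditions: CH2Cl2, rt
Reagents that add atoms: none
Why: Wittig olefination with an α-branched stabilised ylide is expected to give the (E)-trisubstituted enoate.

Step 11
Reactants: 20
Product: 21 (2E)-4-{[tert-butyl(dimethyl)silyl]oxy}-2-methylbut-2-enoic acid
Conditions: LiOH·H2O, THF/MeOH/H2O, rt; then 1 M HCl to pH 4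
Reagents that add atoms: lithium hydroxide [Li+].[OH-]
Why: Saponification of the ethyl ester; the primary silyl ether and the alkene geometry tolerate aqueous hydroxide at room temperature.

Step 12
Reactants: 11; 17
Product: 23 (4S,5S)-4-[(1R,2Z)-1-hydroxy-3-{[(triethylsilyl)oxy]methyl}penta-2,4-dien-1-yl]-5-[(2E)-3-iodo-2-methylprop-2-en-1-yl]-3-methylideneoxolan-2-one, via allylchromium 22 (not isolated)
Conditions: CrCl2 (3 equiv), THF, 0 °C to rt; aq. NH4Cl
Reagents that add atoms: none
Why: Nozaki–Hiyama allylation: the allylchromium adds through its ring carbon C7 on the face opposite the C8 side chain (trans-lactone), and the chair Zimmerman–Traxler transition state with the ring-locked E-type allyl unit and an equatorial dienyl group sets C6 anti to C8, that is (6R,7S) from (8S); the vinyl iodide is inert to CrCl2 without nickel.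

Step 13
Reactants: 23
Product: 24 (4R,5S)-4-[(1R,2Z)-1-{[tert-butyl(dimethyl)silyl]oxy}-3-{[(triethylsilyl)oxy]methyl}penta-2,4-dien-1-yl]-5-[(2E)-3-iodo-2-methylprop-2-en-1-yl]-3-methylideneoxolan-2-one
Conditions: TBSOTf, 2,6-lutidine, CH2Cl2, −78 °C
Reagents that add atoms: tert-butyldimethylsilyl trifluoromethanesulfonate CC(C)(C)[Si](C)(C)OS(=O)(=O)C(F)(F)F
Why: Silylation of the hindered C6 alcohol with the silyl triflate blocks base-induced translactonisation in the later steps; no stereocentre changes (the C7 descriptor changes only by priority).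

Step 14
Reactants: 24
Product: 25 (4R,5S)-4-[(1R,2Z)-1-{[tert-butyl(dimethyl)silyl]oxy}-3-(hydroxymethyl)penta-2,4-dien-1-yl]-5-[(2E)-3-iodo-2-methylprop-2-en-1-yl]-3-methylideneoxolan-2-one
Conditions: PPTS (0.2 equiv), MeOH/CH2Cl2, 0 °C
Reagents that add atoms: none
Why: Mild acid-catalysed methanolysis should cleave the primary triethylsilyl ether much faster than the hindered secondary tert-butyldimethylsilyl ether.

Step 15
Reactants: 25; 21
Product: 26 (2Z,4R)-4-{[tert-butyl(dimethyl)silyl]oxy}-2-ethenyl-4-{(2S,3R)-2-[(2E)-3-iodo-2-methylprop-2-en-1-yl]-4-methylidene-5-oxooxolan-3-yl}but-2-en-1-yl (2E)-4-{[tert-butyl(dimethyl)silyl]oxy}-2-methylbut-2-enoate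
Conditions: DCC, DMAP (0.2 equiv), CH2Cl2, 0 °C to rt
Reagents that add atoms: none
Why: Steglich esterification of the only free hydroxyl group (primary, allylic, C15) installs the side chain before ring closure, so that a single deprotection follows the macrocyclisation.

Step 16
Reactants: 26
Product: 28 [(3aR,4R,5Z,9E,11aS)-4-{[tert-butyl(dimethyl)silyl]oxy}-10-methyl-3-methylidene-2-oxo-2,3,3a,4,7,8,11,11a-octahydrocyclodeca[b]furan-6-yl]methyl (2E)-4-{[tert-butyl(dimethyl)silyl]oxy}-2-methylbut-2-enoate, via homoallylic borane 27 (not isolated)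
Conditions: 9-BBN dimer (1.2 equiv B–H), THF, 0 °C to rt; then syringe-pump addition to Pd(dppf)Cl2 (20 mol%), AsPh3 (40 mol%), Cs2CO3 (3 equiv), DMF/THF/H2O, rt, about 1 mM
Reagents that add atoms: none
Why: 9-BBN, an electrophilic hydroborating agent, adds anti-Markovnikov to the terminal vinyl group (C2=C3) of the diene to give the homoallylic borane 27. Zerovalent palladium inserts into the C1–I bond, base-assisted transmetalation transfers the tethered primary B-alkyl group and reductive elimination forms C1–C2; the closest known reaction type is the macrocyclising B-alkyl Suzuki–Miyaura coupling. The ten-membered carbocycle is closed by ring-contracting C(sp2)–C(sp3) reductive elimination from an eleven-membered palladacycle. No stereocentre is created; the (E) geometry of C1=C10 is carried over with retention from the vinyl iodide, and the C4=C5 geometry and the C6, C7 and C8 centres are not touched. The step needs hydroboration of the diene terminus in preference to the exocyclic C11=C13, an electron-poor acrylate-type alkene, and to the trisubstituted alkenes; the electrophilic character and bulk of 9-BBN, used in slight excess, are relied on for this. It also needs transmetalation to outrun carbopalladation of C11=C13 and ring closure to outrun oligomerisation, for which room temperature, aqueous carbonate and slow addition at high dilution are chosen, helped by the rigid trans-lactone that turns the two chain ends toward each other.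

Step 17
Reactants: 28
Product: 29 [(3aS,4R,5Z,9E,11aS)-4-hydroxy-10-methyl-3-methylidene-2-oxo-2,3,3a,4,7,8,11,11a-octahydrocyclodeca[b]furan-6-yl]methyl (2E)-4-hydroxy-2-methylbut-2-enoate
Conditions: HF·pyridine, pyridine, THF, 0 °C to rt
Reagents that add atoms: none
Why: Buffered fluoride desilylation removes both silyl ethers without base (no acyl migration, translactonisation or conjugate addition) and without strong acid (no transannular cyclisation of the 1(10),4-diene); the C7 descriptor returns to S by priority only.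

Compound list
1 | (S)-epichlorohydrin, (2S)-2-(chloromethyl)oxirane | ClC[C@@H]1CO1 | starting material
2 | ethynyltrimethylsilane | C#C[Si](C)(C)C | starting material
3 | (2S)-1-chloro-5-(trimethylsilyl)pent-4-yn-2-ol | O[C@H](CCl)CC#C[Si](C)(C)C | intermediate
4 | (2S)-2-[3-(trimethylsilyl)prop-2-yn-1-yl]oxirane (silyl epoxide, not isolated) | O1C[C@@H]1CC#C[Si](C)(C)C | intermediate
5 | (3S)-6-(trimethylsilyl)hex-1-en-5-yn-3-ol (silyl enynol, not isolated) | O[C@H](C=C)CC#C[Si](C)(C)C | intermediate
6 | (3S)-hex-1-en-5-yn-3-ol | O[C@H](C=C)CC#C | intermediate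
7 | dimethyl{(1E,4S)-4-[(dimethylalumanyl)oxy]-2-methylhexa-1,5-dien-1-yl}alumane (alkenylalane, not isolated) | C[Al](C)O[C@H](C=C)C/C(C)=C/[Al](C)C | intermediate
8 | (3S,5E)-6-iodo-5-methylhexa-1,5-dien-3-ol | O[C@H](C=C)C/C(C)=C/I | intermediate
9 | 2-(bromomethyl)prop-2-enoic acid | OC(=O)C(=C)CBr | starting material
10 | (3S,5E)-6-iodo-5-methylhexa-1,5-dien-3-yl 2-(bromomethyl)prop-2-enoate | C=C(CBr)C(=O)O[C@H](C=C)C/C(C)=C/I | intermediate
11 | (5S)-3-(bromomethyl)-5-[(2E)-3-iodo-2-methylprop-2-en-1-yl]furan-2(5H)-one | O=C1O[C@@H](C/C(C)=C/I)C=C1CBr | intermediate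
12 | methyl 4-hydroxybut-2-ynoate | COC(=O)C#CCO | starting material
13 | methyl 4-[(triethylsilyl)oxy]but-2-ynoate | COC(=O)C#CCO[Si](CC)(CC)CC | intermediate
14 | vinylmagnesium bromide | C=C[Mg]Br | starting material
15 | methyl (2Z)-3-{[(triethylsilyl)oxy]methyl}penta-2,4-dienoate | COC(=O)/C=C(/C=C)CO[Si](CC)(CC)CC | intermediate
16 | (2Z)-3-{[(triethylsilyl)oxy]methyl}penta-2,4-dien-1-ol | OC/C=C(/C=C)CO[Si](CC)(CC)CC | intermediate
17 | (2Z)-3-{[(triethylsilyl)oxy]methyl}penta-2,4-dienal | O=C/C=C(/C=C)CO[Si](CC)(CC)CC | intermediate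
18 | {[tert-butyl(dimethyl)silyl]oxy}acetaldehyde | O=CCO[Si](C)(C)C(C)(C)C | starting material
19 | ethyl 2-(triphenyl-λ5-phosphanylidene)propanoate | CCOC(=O)C(C)=P(c1ccccc1)(c1ccccc1)c1ccccc1 | starting material
20 | ethyl (2E)-4-{[tert-butyl(dimethyl)silyl]oxy}-2-methylbut-2-enoate | CCOC(=O)/C(C)=C/CO[Si](C)(C)C(C)(C)C | intermediate
21 | (2E)-4-{[tert-butyl(dimethyl)silyl]oxy}-2-methylbut-2-enoic acid | OC(=O)/C(C)=C/CO[Si](C)(C)C(C)(C)C | intermediate
22 | dichloro{[(5S)-5-[(2E)-3-iodo-2-methylprop-2-en-1-yl]-2-oxo-2,5-dihydrofuran-3-yl]methyl}chromium (allylchromium, trivalent chromium, not isolated) | Cl[Cr](Cl)CC1=C[C@H](C/C(C)=C/I)OC1=O | intermediate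
23 | (4S,5S)-4-[(1R,2Z)-1-hydroxy-3-{[(triethylsilyl)oxy]methyl}penta-2,4-dien-1-yl]-5-[(2E)-3-iodo-2-methylprop-2-en-1-yl]-3-methylideneoxolan-2-one | C=C1C(=O)O[C@@H](C/C(C)=C/I)[C@@H]1[C@H](O)/C=C(/C=C)CO[Si](CC)(CC)CC | intermediate
24 | (4R,5S)-4-[(1R,2Z)-1-{[tert-butyl(dimethyl)silyl]oxy}-3-{[(triethylsilyl)oxy]methyl}penta-2,4-dien-1-yl]-5-[(2E)-3-iodo-2-methylprop-2-en-1-yl]-3-methylideneoxolan-2-one | C=C1C(=O)O[C@@H](C/C(C)=C/I)[C@@H]1[C@H](O[Si](C)(C)C(C)(C)C)/C=C(/C=C)CO[Si](CC)(CC)CC | intermediate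
25 | (4R,5S)-4-[(1R,2Z)-1-{[tert-butyl(dimethyl)silyl]oxy}-3-(hydroxymethyl)penta-2,4-dien-1-yl]-5-[(2E)-3-iodo-2-methylprop-2-en-1-yl]-3-methylideneoxolan-2-one | C=C1C(=O)O[C@@H](C/C(C)=C/I)[C@@H]1[C@H](O[Si](C)(C)C(C)(C)C)/C=C(/C=C)CO | intermediate
26 | (2Z,4R)-4-{[tert-butyl(dimethyl)silyl]oxy}-2-ethenyl-4-{(2S,3R)-2-[(2E)-3-iodo-2-methylprop-2-en-1-yl]-4-methylidene-5-oxooxolan-3-yl}but-2-en-1-yl (2E)-4-{[tert-butyl(dimethyl)silyl]oxy}-2-methylbut-2-enoate | C=C1C(=O)O[C@@H](C/C(C)=C/I)[C@@H]1[C@H](O[Si](C)(C)C(C)(C)C)/C=C(/C=C)COC(=O)/C(C)=C/CO[Si](C)(C)C(C)(C)C | intermediate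
27 | B-alkyl-9-BBN adduct of 26: 9-borabicyclo[3.3.1]nonan-9-yl on C2, C3 now CH2, all else as in 26 (homoallylic borane, not isolated) | C=C1C(=O)O[C@@H](C/C(C)=C/I)[C@@H]1[C@H](O[Si](C)(C)C(C)(C)C)/C=C(/CCB2C3CCCC2CCC3)COC(=O)/C(C)=C/CO[Si](C)(C)C(C)(C)C | intermediate
28 | [(3aR,4R,5Z,9E,11aS)-4-{[tert-butyl(dimethyl)silyl]oxy}-10-methyl-3-methylidene-2-oxo-2,3,3a,4,7,8,11,11a-octahydrocyclodeca[b]furan-6-yl]methyl (2E)-4-{[tert-butyl(dimethyl)silyl]oxy}-2-methylbut-2-enoate | C=C1C(=O)O[C@H]2C/C(C)=C/CC/C(COC(=O)/C(C)=C/CO[Si](C)(C)C(C)(C)C)=C/[C@@H](O[Si](C)(C)C(C)(C)C)[C@H]12 | intermediate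
29 | [(3aS,4R,5Z,9E,11aS)-4-hydroxy-10-methyl-3-methylidene-2-oxo-2,3,3a,4,7,8,11,11a-octahydrocyclodeca[b]furan-6-yl]methyl (2E)-4-hydroxy-2-methylbut-2-enoate, CNP0326626.1 | C=C1C(=O)O[C@H]2C/C(C)=C/CC/C(COC(=O)/C(C)=C/CO)=C/[C@@H](O)[C@H]12 | target

Total step count: 17.
Longest linear sequence: 11 steps (steps 1 to 5, then 12 to 17).

Steps most likely to fail

Step 16. The borane may attack the exocyclic C11=C13 alkene, the vinylpalladium may insert into that alkene, or chains may couple with each other faster than the strained ten-membered ring closes. Fallback: setting out from 26, conjugate addition of benzeneselenol (PhSeH, cat. Et3N, CH2Cl2, 0 °C) masks the exocyclic methylene as the phenylselanylmethyl lactone F1. Hydroboration with 9-BBN then gives the borane F2 (not isolated), and the same Pd(dppf)Cl2/Cs2CO3 ring closure gives the macrocyclic selenide F3. Oxidation (H2O2, pyridine, CH2Cl2, 0 °C) gives the selenoxide F4 (not isolated), whose syn-elimination at or below room temperature restores C11=C13 and rejoins the route at 28.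

Step 12. Simple diastereoselection at the new carbinol carbon may erode through a boat or open transition state, giving a mixture at C6. Fallback: setting out from 23 obtained together with its carbinol epimer, Dess–Martin oxidation (NaHCO3, CH2Cl2, 0 °C) converges both epimers on the dienone F5. Corey–Bakshi–Shibata reduction with the (R)-methyl oxazaborolidine and catecholborane (toluene, −78 °C, dienyl group taken as the large substituent) then sets C6 under reagent control and comes back at 23.

Step 5. The allylic bromide may deactivate the ruthenium carbene, and initiation at the electron-poor 1,1-disubstituted alkene may be slow; the same bromide may also be attacked during the preceding esterification. Fallback: setting out from 8, commercial ethyl 2-(hydroxymethyl)acrylate is silylated (TBSCl, imidazole) to the silyl ether ester F6 and saponified (LiOH) to the acid F7. Steglich esterification of 8 with F7 gives the diene ester F8, ring-closing metathesis gives the silyloxymethyl butenolide F9, HF·pyridine gives the hydroxymethyl butenolide F10, and Appel bromination (CBr4, PPh3, CH2Cl2, 0 °C) comes back at 11.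

Further compounds
F1 | step 16 | phenylselenide adduct of 26: 3-[(phenylselanyl)methyl]oxolan-2-one in place of the 3-methylidene lactone, C11 epimers, all else as in 26 | c1ccccc1[Se]CC2C(=O)O[C@@H](C/C(C)=C/I)[C@@H]2[C@H](O[Si](C)(C)C(C)(C)C)/C=C(/C=C)COC(=O)/C(C)=C/CO[Si](C)(C)C(C)(C)C
F2 | step 16 | B-alkyl-9-BBN adduct of F1 (boron on C2, not isolated) | c1ccccc1[Se]CC2C(=O)O[C@@H](C/C(C)=C/I)[C@@H]2[C@H](O[Si](C)(C)C(C)(C)C)/C=C(/CCB3C4CCCC3CCC4)COC(=O)/C(C)=C/CO[Si](C)(C)C(C)(C)C
F3 | step 16 | macrocyclic selenide: 28 with 3-[(phenylselanyl)methyl] in place of 3-methylidene, C11 epimers | c1ccccc1[Se]CC1C(=O)O[C@H]2C/C(C)=C/CC/C(COC(=O)/C(C)=C/CO[Si](C)(C)C(C)(C)C)=C/[C@@H](O[Si](C)(C)C(C)(C)C)[C@H]12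
F4 | step 16 | selenoxide of F3 (not isolated) | O=[Se](c1ccccc1)CC1C(=O)O[C@H]2C/C(C)=C/CC/C(COC(=O)/C(C)=C/CO[Si](C)(C)C(C)(C)C)=C/[C@@H](O[Si](C)(C)C(C)(C)C)[C@H]12
F5 | step 12 | (4R,5S)-5-[(2E)-3-iodo-2-methylprop-2-en-1-yl]-3-methylidene-4-[(2Z)-3-{[(triethylsilyl)oxy]methyl}penta-2,4-dienoyl]oxolan-2-one | C=C1C(=O)O[C@@H](C/C(C)=C/I)[C@@H]1C(=O)/C=C(/C=C)CO[Si](CC)(CC)CC
F6 | step 5 | ethyl 2-({[tert-butyl(dimethyl)silyl]oxy}methyl)prop-2-enoate | C=C(CO[Si](C)(C)C(C)(C)C)C(=O)OCC
F7 | step 5 | 2-({[tert-butyl(dimethyl)silyl]oxy}methyl)prop-2-enoic acid | C=C(CO[Si](C)(C)C(C)(C)C)C(=O)O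
F8 | step 5 | (3S,5E)-6-iodo-5-methylhexa-1,5-dien-3-yl 2-({[tert-butyl(dimethyl)silyl]oxy}methyl)prop-2-enoate | C=C(CO[Si](C)(C)C(C)(C)C)C(=O)O[C@H](C=C)C/C(C)=C/I
F9 | step 5 | (5S)-3-({[tert-butyl(dimethyl)silyl]oxy}methyl)-5-[(2E)-3-iodo-2-methylprop-2-en-1-yl]furan-2(5H)-one | O=C1O[C@@H](C/C(C)=C/I)C=C1CO[Si](C)(C)C(C)(C)C
F10 | step 5 | (5S)-3-(hydroxymethyl)-5-[(2E)-3-iodo-2-methylprop-2-en-1-yl]furan-2(5H)-one | O=C1O[C@@H](C/C(C)=C/I)C=C1CO
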